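**Strategy.** The hydroxylated retro end group (ring C1'–C6' with C4'=C5', exocyclic C6'=C7', then C8'=C9' bearing methyl C19'; carotenoid numbering) is the dehydration product of a β-ionol-type carbinol, so the C9'–C10' single bond is disconnected as a carbonyl addition. In the key step a C27 polyenyllithium (C10' carbanion; keto ring masked as a dioxolane-bearing β-ring with a C9 carbinol) adds to the C9' ketone of (3R)-3-silyloxy-β-ionone, and acid quench in the same flask strips both tertiary hydroxyls together with the C4 and C4' ring protons, the dioxolane and the silyl group. Two ordinary β-ionone-type ends thus become the bis-retro dodecaene chromophore at once.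

Key step: step 11

Remark: (4R,6R)-actinol, 1,4-dioxane-2,3-diol, diethyl (3-cyano-2-methylallyl)phosphonate and 2,2,6-trimethylcyclohexane-1,4-dione are taken as purchasable; the 3R centre of actinol becomes 3'S in the target only because C4' turns sp2 and then outranks C2'.

Step 1
Reactants: 1 1,4-dioxane-2,3-diol (glyoxal equivalent); 2 diethyl (E)-(3-cyano-2-methylallyl)phosphonate (commercial E/Z mixture usable)
Product: 4 (2E,4E,6E,8E)-3,8-dimethyldeca-2,4,6,8-tetraenedinitrile, via sodium phosphonate carbanion 3 (not isolated)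
Conditions: NaH (4.4 equiv), 2 (2.2 equiv), THF, 0 °C; then 1, 0 °C → rt; I2 (cat.), toluene, daylight; recrystallisation
Reagents that add atoms: none
Why: Twofold Horner–Wadsworth–Emmons olefination: base opens the bis-hemiacetal to glyoxal, the allylic phosphonate anion should give the two new disubstituted double bonds E, and the trisubstituted C=C geometry, which scrambles in the delocalised anion, should be driven to all-E by iodine-catalysed equilibration and crystallisation of the symmetric dinitrile.

Step 2
Reactants: 4 (2E,4E,6E,8E)-3,8-dimethyldeca-2,4,6,8-tetraenedinitrile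
Product: 6 (2E,4E,6E,8E)-3,8-dimethyldeca-2,4,6,8-tetraenedial, via bis(N-diisobutylaluminio) aldimine 5 (not isolated)
Conditions: i-Bu2AlH (2.4 equiv), CH2Cl2, –78 °C; then wet SiO2, 0 °C → rt
Reagents that add atoms: water, O
Why: Partial nitrile reduction with i-Bu2AlH: one hydride per C≡N gives the N-aluminio aldimine, which is not reduced further at –78 °C and is hydrolysed to the aldehyde on wet silica, the conjugated tetraene being inert to the reagent.

Step 3
Reactants: 6 (2E,4E,6E,8E)-3,8-dimethyldeca-2,4,6,8-tetraenedial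
Product: 7 (1E,3E,5E,7E,9E,11E)-1,12-diiodo-4,9-dimethyldodeca-1,3,5,7,9,11-hexaene
Conditions: CHI3 (4 equiv), CrCl2 (12 equiv), THF, 0 °C → rt, dark
Reagents that add atoms: iodoform, IC(I)I
Why: Twofold Takai olefination: the geminal dichromium species from CHI3 and CrCl2 adds to each enal carbonyl and eliminates to the (E)-iodoalkene under neutral, non-basic conditions that should spare the polyene.

Step 4
Reactants: 8 2,2,6-trimethylcyclohexane-1,4-dione (racemic)
Product: 9 7,9,9-trimethyl-1,4-dioxaspiro[4.5]decan-8-one (racemic)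
Conditions: ethylene glycol (1.1 equiv), p-TsOH·H2O (cat.), toluene, reflux, Dean–Stark
Reagents that add atoms: ethylene glycol, OCCO
Why: Acid-catalysed ketalisation with azeotropic removal of water should be selective for the unhindered C4 carbonyl, because the C1 carbonyl is flanked by a quaternary and a tertiary carbon.

Step 5
Reactants: 9 7,9,9-trimethyl-1,4-dioxaspiro[4.5]decan-8-one
Product: 11 7,9,9-trimethyl-1,4-dioxaspiro[4.5]dec-7-en-8-yl trifluoromethanesulfonate, via lithium enolate 10 (not isolated)
Conditions: LiN(i-Pr)2 (1.2 equiv), THF, –78 °C; PhNTf2 (1.2 equiv), –78 °C → rt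
Reagents that add atoms: N-phenylbis(trifluoromethanesulfonimide), O=S(=O)(N(c1ccccc1)S(=O)(=O)C(F)(F)F)C(F)(F)F
Why: Enolate O-triflation: the ketone has a single α-hydrogen, so only one enolate can form, and its oxygen is sulfonylated by PhNTf2 to the tetrasubstituted enol triflate, the dioxolane being inert to base.

Step 6
Reactants: 11 7,9,9-trimethyl-1,4-dioxaspiro[4.5]dec-7-en-8-yl trifluoromethanesulfonate
Product: 12 (E)-4-(7,9,9-trimethyl-1,4-dioxaspiro[4.5]dec-7-en-8-yl)but-3-en-2-one (3,3-ethylenedioxy-β-ionone)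
Conditions: methyl vinyl ketone (3 equiv), Pd(OAc)2 (5 mol %), PPh3 (10 mol %), Et3N (2 equiv), DMF, 70 °C
Reagents that add atoms: methyl vinyl ketone, C=CC(C)=O
Why: Heck reaction: oxidative addition of the enol triflate to zerovalent palladium, insertion of methyl vinyl ketone at its unsubstituted terminus and syn β-hydride elimination should give the (E)-dienone, that is, the β-ionone side chain.

Step 7
Reactants: 13 (4R,6R)-4-hydroxy-2,2,6-trimethylcyclohexan-1-one (actinol)
Product: 14 (4R,6R)-4-(triethylsilyloxy)-2,2,6-trimethylcyclohexan-1-one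
Conditions: Et3SiCl (1.2 equiv), imidazole (2.5 equiv), CH2Cl2, 0 °C → rt
Reagents that add atoms: chlorotriethylsilane, CC[Si](Cl)(CC)CC
Why: Silyl ether formation at the only hydroxyl; the triethylsilyl group should survive enolate and palladium chemistry yet fall in the dilute acid of step 11, and the carbinol centre is not touched.

Step 8
Reactants: 14 (4R,6R)-4-(triethylsilyloxy)-2,2,6-trimethylcyclohexan-1-one
Product: 16 (4R)-4-(triethylsilyloxy)-2,6,6-trimethylcyclohex-1-en-1-yl trifluoromethanesulfonate, via lithium enolate 15 (not isolated)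
Conditions: LiN(i-Pr)2 (1.2 equiv), THF, –78 °C; PhNTf2 (1.2 equiv), –78 °C → rt
Reagents that add atoms: N-phenylbis(trifluoromethanesulfonimide), O=S(=O)(N(c1ccccc1)S(=O)(=O)C(F)(F)F)C(F)(F)F
Why: Enolate O-triflation as in step 5; deprotonation erases the α-methyl stereocentre, which is not needed, and leaves the remote silyloxy-bearing centre unchanged.

Step 9
Reactants: 16 (4R)-4-(triethylsilyloxy)-2,6,6-trimethylcyclohex-1-en-1-yl trifluoromethanesulfonate
Product: 17 (R,E)-4-[4-(triethylsilyloxy)-2,6,6-trimethylcyclohex-1-en-1-yl]but-3-en-2-one ((3R)-3-(triethylsilyloxy)-β-ionone)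
Conditions: methyl vinyl ketone (3 equiv), Pd(OAc)2 (5 mol %), PPh3 (10 mol %), Et3N (2 equiv), DMF, 70 °C
Reagents that add atoms: methyl vinyl ketone, C=CC(C)=O
Why: Heck reaction as in step 6, expected to give the (E)-enone without touching the silyl ether or the stereocentre.

Step 10
Reactants: 7 (1E,3E,5E,7E,9E,11E)-1,12-diiodo-4,9-dimethyldodeca-1,3,5,7,9,11-hexaene; 12 3,3-ethylenedioxy-β-ionone
Product: 19 (1E,4E,6E,8E,10E,12E,14E)-15-iodo-3,7,12-trimethyl-1-(7,9,9-trimethyl-1,4-dioxaspiro[4.5]dec-7-en-8-yl)pentadeca-1,4,6,8,10,12,14-heptaen-3-ol (carbinol epimers), via lithio iodohexaene 18 (not isolated)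
Conditions: 7 (3.0 equiv), t-BuLi (2.1 equiv), THF–Et2O, –78 °C, dark; then 12 (1.0 equiv), –78 °C; H2O; excess 7 recovered
Reagents that add atoms: none
Why: Iodine–lithium exchange (two equivalents of t-BuLi, retention of E geometry) should be much faster than addition of the base to the polyene, the excess of diiodide keeps it at one terminus, and the alkenyllithium then undergoes 1,2-addition to the methyl ketone; the new carbinol centre forms as both epimers, which is immaterial because step 11 destroys it.

Step 11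
Reactants: 19 C27 iodo carbinol; 17 (3R)-3-(triethylsilyloxy)-β-ionone
Product: 22 (3'S,6E,6'E)-3'-hydroxy-4',5'-didehydro-4,5'-retro-β,β-caroten-3-one (target), via dilithio species 20 (not isolated), via bis-carbinol 21 (not isolated)
Conditions: MeLi (1.05 equiv), THF–Et2O, –78 °C; t-BuLi (2.1 equiv), –78 °C; 17 (1.3 equiv), –78 → –40 °C; then aq. HCl (1 M, 4 equiv), THF, 0 °C → rt, Ar, dark; NaHCO3; chromatography and crystallisation in the dark
Reagents that add atoms: water, O
Why: MeLi first turns the C9 hydroxyl into its lithium alkoxide, t-BuLi then exchanges the terminal iodide for lithium with retention of the E geometry, and the C10' carbanion adds to the C9' carbonyl of 17 to form the C9'–C10' bond, the closest known reaction type being the 1,2-addition of alkenyllithium or alkenylmagnesium reagents to β-ionone. On acidification each tertiary, doubly allylic carbinol ionises to a polyenyl cation delocalised into its ring, and loss of a proton from C4' (and from C4 at the other end) gives the retro arrangement C4'=C5', C6'=C7', C8'=C9', as known from the acid dehydration of retinol-type carbinols to retro polyenes; the same acid hydrolyses the dioxolane, now allylic to the polyene, and cleaves the Si–O bond. No ring is closed and no stereocentre is created: C3' is carried unchanged from actinol because only its Si–O bond breaks, and the two carbinol centres of 21 are destroyed. The selectivity needed is proton loss from the ring methylenes rather than from the C19 and C19' methyl groups, which should be secured by thermodynamic control, since reversible protonation funnels cross-conjugated isomers into the fully conjugated dodecaene and C4–H becomes α to the unmasked C3 carbonyl. The second requirement is that the allylic C3' carbinol survives, which brief exposure to dilute acid at 0 °C is meant to secure. A mixture of geometric isomers about C6=C7 and C6'=C7' is to be expected; the (6E,6'E) isomer should be separable and the others can be re-equilibrated.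

**Compound list**

1 | 1,4-dioxane-2,3-diol (glyoxal equivalent; configuration immaterial) | OC1OCCOC1O | starting material
2 | diethyl (E)-(3-cyano-2-methylallyl)phosphonate | CCOP(=O)(OCC)C/C(C)=C/C#N | starting material
3 | sodium salt of the α-carbanion of 2 | [Na+].CCOP(=O)(OCC)[CH-]/C(C)=C/C#N | intermediate
4 | (2E,4E,6E,8E)-3,8-dimethyldeca-2,4,6,8-tetraenedinitrile | N#C/C=C(C)/C=C/C=C/C(C)=C/C#N | intermediate
5 | bis(N-diisobutylaluminio) aldimine of 6 | CC(C)C[Al](CC(C)C)N=C/C=C(C)/C=C/C=C/C(C)=C/C=N[Al](CC(C)C)CC(C)C | intermediate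
6 | (2E,4E,6E,8E)-3,8-dimethyldeca-2,4,6,8-tetraenedial | O=C/C=C(C)/C=C/C=C/C(C)=C/C=O | intermediate
7 | (1E,3E,5E,7E,9E,11E)-1,12-diiodo-4,9-dimethyldodeca-1,3,5,7,9,11-hexaene | I/C=C/C=C(C)/C=C/C=C/C(C)=C/C=C/I | intermediate
8 | 2,2,6-trimethylcyclohexane-1,4-dione (racemic) | CC1CC(=O)CC(C)(C)C1=O | starting material
9 | 7,9,9-trimethyl-1,4-dioxaspiro[4.5]decan-8-one (racemic) | CC1CC2(CC(C)(C)C1=O)OCCO2 | intermediate
10 | lithium 7,9,9-trimethyl-1,4-dioxaspiro[4.5]dec-7-en-8-olate | [Li]OC1=C(C)CC2(CC1(C)C)OCCO2 | intermediate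
11 | 7,9,9-trimethyl-1,4-dioxaspiro[4.5]dec-7-en-8-yl trifluoromethanesulfonate | O=S(=O)(OC1=C(C)CC2(CC1(C)C)OCCO2)C(F)(F)F | intermediate
12 | (E)-4-(7,9,9-trimethyl-1,4-dioxaspiro[4.5]dec-7-en-8-yl)but-3-en-2-one | CC(=O)/C=C/C1=C(C)CC2(CC1(C)C)OCCO2 | intermediate
13 | (4R,6R)-4-hydroxy-2,2,6-trimethylcyclohexan-1-one (actinol) | O=C1[C@H](C)C[C@@H](O)CC1(C)C | starting material
14 | (4R,6R)-4-(triethylsilyloxy)-2,2,6-trimethylcyclohexan-1-one | O=C1[C@H](C)C[C@@H](O[Si](CC)(CC)CC)CC1(C)C | intermediate
15 | lithium (4R)-4-(triethylsilyloxy)-2,6,6-trimethylcyclohex-1-en-1-olate | [Li]OC1=C(C)C[C@@H](O[Si](CC)(CC)CC)CC1(C)C | intermediate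
16 | (4R)-4-(triethylsilyloxy)-2,6,6-trimethylcyclohex-1-en-1-yl trifluoromethanesulfonate | O=S(=O)(OC1=C(C)C[C@@H](O[Si](CC)(CC)CC)CC1(C)C)C(F)(F)F | intermediate
17 | (R,E)-4-[4-(triethylsilyloxy)-2,6,6-trimethylcyclohex-1-en-1-yl]but-3-en-2-one | CC(=O)/C=C/C1=C(C)C[C@@H](O[Si](CC)(CC)CC)CC1(C)C | intermediate
18 | (1E,3E,5E,7E,9E,11E)-12-iodo-4,9-dimethyldodeca-1,3,5,7,9,11-hexaen-1-yllithium | [Li]/C=C/C=C(C)/C=C/C=C/C(C)=C/C=C/I | intermediate
19 | (1E,4E,6E,8E,10E,12E,14E)-15-iodo-3,7,12-trimethyl-1-(7,9,9-trimethyl-1,4-dioxaspiro[4.5]dec-7-en-8-yl)pentadeca-1,4,6,8,10,12,14-heptaen-3-ol (C3 epimers) | I/C=C/C=C(C)/C=C/C=C/C(C)=C/C=C/C(C)(O)/C=C/C1=C(C)CC2(CC1(C)C)OCCO2 | intermediate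
20 | O,C-dilithio derivative of 19 (lithium alkoxide at C3, alkenyllithium at C15) | [Li]/C=C/C=C(C)/C=C/C=C/C(C)=C/C=C/C(C)(O[Li])/C=C/C1=C(C)CC2(CC1(C)C)OCCO2 | intermediate
21 | (1E,4E,6E,8E,10E,12E,14E,17E)-3,7,12,16-tetramethyl-1-(7,9,9-trimethyl-1,4-dioxaspiro[4.5]dec-7-en-8-yl)-18-[(4R)-4-(triethylsilyloxy)-2,6,6-trimethylcyclohex-1-en-1-yl]octadeca-1,4,6,8,10,12,14,17-octaene-3,16-diol (C3 and C16 epimers) | CC(O)(/C=C/C1=C(C)C[C@@H](O[Si](CC)(CC)CC)CC1(C)C)/C=C/C=C(C)/C=C/C=C/C(C)=C/C=C/C(C)(O)/C=C/C2=C(C)CC3(CC2(C)C)OCCO3 | intermediate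
22 | (3'S,6E,6'E)-3'-hydroxy-4',5'-didehydro-4,5'-retro-β,β-caroten-3-one | CC1=CC(=O)CC(C)(C)\C1=C/C=C(C)/C=C/C=C(C)/C=C/C=C/C(C)=C/C=C/C(C)=C/C=C1/C(C)=C[C@@H](O)CC1(C)C | target

**Step count.** Total: 11 steps. Longest linear sequence: 5 steps (1, 2, 3, 10, 11 or 4, 5, 6, 10, 11).

**Steps most likely to fail**

1. Step 11. Once the retro system has formed, the C3' carbinol is allylic to the whole dodecaene and may ionise in the acid stage, with loss of configuration or of water; proton loss may also be incompletely regioselective. Fallback, setting out from 19 and coming back at 22: the lithio species 20 is added to ketone 12 in place of 17, so that the acid stage acts on the symmetrical bis-dioxolane bis-carbinol F1 and should deliver (6E,6'E)-rhodoxanthin F2, which carries no acid-labile carbinol. One of its two equivalent ring carbonyls is then reduced with catecholborane and (R)-2-methyl-CBS-oxazaborolidine in toluene at –78 °C (Corey–Bakshi–Shibata reduction, the C4'=C5' flank expected to act as the large group), which should give 22 with C3' set by the catalyst. Diol from over-reduction would be returned to F2 with MnO2.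

2. Step 10. Exchange may run on to the dilithio hexaene, and the iodo-polyenyllithium may decay (proton capture, addition to a polyene) before it meets the ketone. Fallback, setting out from 6 and coming back at 19: twofold Colvin homologation of the dial with LiC(N2)SiMe3 gives (3E,5E,7E,9E)-4,9-dimethyldodeca-3,5,7,9-tetraene-1,11-diyne F3. Its mono-acetylide (LiN(SiMe3)2, F3 in excess, THF, –78 °C) adds to 12 to give the diynyl carbinol F4. NaAlH2(OCH2CH2OCH3)2 then reduces only the alkyne next to the carbinol, by alkoxide-directed trans-hydroalumination, to give the (E)-configured enynyl carbinol F5. Hydrozirconation of the remaining terminal alkyne with Cp2Zr(H)Cl followed by iodinolysis should return 19.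

3. Step 9 (the same holds for step 6). Oxidative addition and carbopalladation at the tetrasubstituted, doubly flanked enol triflate may be slow, so that reduction of the triflate or polymerisation of the enone takes over. Fallback, setting out from 16 and coming back at 17: Stille coupling with (E)-4-(tributylstannyl)but-3-en-2-one (Pd2(dba)3, AsPh3, CuI, NMP, 50 °C), in which the enone arrives as a preformed alkenyl nucleophile by transmetalation instead of by alkene insertion; this makes no new compound (F0).

**Further compounds**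

F1 | step 11 | (1E,4E,6E,8E,10E,12E,14E,17E)-3,7,12,16-tetramethyl-1,18-bis(7,9,9-trimethyl-1,4-dioxaspiro[4.5]dec-7-en-8-yl)octadeca-1,4,6,8,10,12,14,17-octaene-3,16-diol (not isolated) | CC(O)(/C=C/C1=C(C)CC2(CC1(C)C)OCCO2)/C=C/C=C(C)/C=C/C=C/C(C)=C/C=C/C(C)(O)/C=C/C3=C(C)CC4(CC3(C)C)OCCO4
F2 | step 11 | (6E,6'E)-rhodoxanthin (4',5'-didehydro-4,5'-retro-β,β-carotene-3,3'-dione) | CC1=CC(=O)CC(C)(C)\C1=C/C=C(C)/C=C/C=C(C)/C=C/C=C/C(C)=C/C=C/C(C)=C/C=C1/C(C)=CC(=O)CC1(C)C
F3 | step 10 | (3E,5E,7E,9E)-4,9-dimethyldodeca-3,5,7,9-tetraene-1,11-diyne | C#C/C=C(C)/C=C/C=C/C(C)=C/C#C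
F4 | step 10 | (1E,6E,8E,10E,12E)-3,7,12-trimethyl-1-(7,9,9-trimethyl-1,4-dioxaspiro[4.5]dec-7-en-8-yl)pentadeca-1,6,8,10,12-pentaene-4,14-diyn-3-ol | C#C/C=C(C)/C=C/C=C/C(C)=C/C#CC(C)(O)/C=C/C1=C(C)CC2(CC1(C)C)OCCO2
F5 | step 10 | (1E,4E,6E,8E,10E,12E)-3,7,12-trimethyl-1-(7,9,9-trimethyl-1,4-dioxaspiro[4.5]dec-7-en-8-yl)pentadeca-1,4,6,8,10,12-hexaen-14-yn-3-ol | C#C/C=C(C)/C=C/C=C/C(C)=C/C=C/C(C)(O)/C=C/C1=C(C)CC2(CC1(C)C)OCCO2
F0 | step 9 | none | none
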